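**Retrosynthetic overview**

1. Target ⇐ primary alcohol 30 (oxidation) ⇐ allylic-diazene reductive transposition of dienyl carbinol 26, which places the (Z)-exocyclic C2=C3' alkene ⇐ ring-B dienyllithium 25 + dioxanyl propanal 16.
2. C6–C1' bond (quaternary peroxide carbon) ⇐ axial allylation of the 6-methyl peroxycarbenium ion, cis to the C3 side chain.
3. 1,2-Dioxane ⇐ insertion of O2 into the C6–C3 bond of 1-methyl-2-alkylcyclobutanol 8 (four- to six-membered ring expansion); 8 ⇐ 2-substituted cyclobutanone ⇐ methyl (2R)-3-hydroxy-2-methylpropanoate.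
4. Enabling feature: O1–O2 bridges C3 and C6, which are also joined through C4–C5, so C3–C4–C5–C6 is a cyclobutane once the peroxide is taken out. C6 (methyl, oxygen) is the carbinol carbon and becomes the hemiketal and latent cation; C3 is the more substituted radical terminus.
5. Ring order: rings A and B (bought as the aromatic tetralone, diene pattern set by Birch reduction) → cyclobutane → 1,2-dioxane (key step).

Key step: step 6

Remark: locants C3–C6 and O1–O2 (dioxane), C1'–C3' (chain from C6) and C1–C8a (bicycle, naphthalene locants) follow the target throughout, also in the compound names. Centres that are erased later are carried as mixtures. The radical ring expansion cannot control C3, so both C3 epimers are carried from step 6 and the wrong series is removed at step 8.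

**Route**

Step 1
Reactants: 1 methyl (2R)-3-hydroxy-2-methylpropanoate
Product: 2 methyl (2R)-3-[(tert-butyldiphenylsilyl)oxy]-2-methylpropanoate
Conditions: TBDPSCl, imidazole, CH2Cl2, 0 °C to rt
Reagents that add atoms: tert-butyl(chloro)diphenylsilane, CC(C)(C)[Si](Cl)(c1ccccc1)c1ccccc1
Why: Silyl ether formation at the primary alcohol gives a group that survives acid, organometallics and Lewis acids up to step 19; the stereocentre is untouched.

Step 2
Reactants: 2 methyl (2R)-3-[(tert-butyldiphenylsilyl)oxy]-2-methylpropanoate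
Product: 3 (2R)-3-[(tert-butyldiphenylsilyl)oxy]-2-methylpropanal
Conditions: DIBAL-H, CH2Cl2, −78 °C
Reagents that add atoms: none
Why: Partial ester reduction with diisobutylaluminium hydride stops at the aluminium hemiacetal at −78 °C, and cold non-basic work-up with immediate use keeps the α-stereocentre.

Step 3
Reactants: 4 cyclopropyl phenyl sulfide; 3 (2R)-3-[(tert-butyldiphenylsilyl)oxy]-2-methylpropanal
Product: 6 (2R)-3-[(tert-butyldiphenylsilyl)oxy]-2-methyl-1-[1-(phenylsulfanyl)cyclopropyl]propan-1-ol (both C1 epimers), via 1-lithio-1-(phenylsulfanyl)cyclopropane 5 (not isolated)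
Conditions: n-BuLi, THF, 0 °C; then 3, −78 °C; NH4Cl (aq)
Reagents that add atoms: none
Why: The sulfur-stabilised cyclopropyllithium adds 1,2 to the aldehyde without enolising it (organolithium carbonyl addition); the new carbinol centre becomes the migration terminus in step 4, so its configuration is irrelevant.

Step 4
Reactants: 6 (2R)-3-[(tert-butyldiphenylsilyl)oxy]-2-methyl-1-[1-(phenylsulfanyl)cyclopropyl]propan-1-ol
Product: 7 2-[(2S)-1-[(tert-butyldiphenylsilyl)oxy]propan-2-yl]cyclobutan-1-one (both ring epimers)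
Conditions: p-TsOH·H2O (cat.), wet benzene, 80 °C
Reagents that add atoms: water, O
Why: Ionisation of the cyclopropylcarbinol triggers ring expansion to the sulfur-stabilised cyclobutyl cation, and hydrolysis of the thionium ion gives the 2-substituted cyclobutanone (cyclopropylcarbinyl-to-cyclobutyl semipinacol-type rearrangement); the side-chain stereocentre is not involved.

Step 5
Reactants: 7 2-[(2S)-1-[(tert-butyldiphenylsilyl)oxy]propan-2-yl]cyclobutan-1-one
Product: 8 2-[(2S)-1-[(tert-butyldiphenylsilyl)oxy]propan-2-yl]-1-methylcyclobutan-1-ol (ring stereoisomers)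
Conditions: MeMgBr, THF, −78 °C to 0 °C; NH4Cl (aq)
Reagents that add atoms: methylmagnesium bromide, C[Mg]Br
Why: Grignard addition to the strained, electrophilic cyclobutanone gives the tertiary cyclobutanol; both ring centres are erased in step 6, so all stereoisomers converge.

Step 6
Reactants: 8 2-[(2S)-1-[(tert-butyldiphenylsilyl)oxy]propan-2-yl]-1-methylcyclobutan-1-ol
Product: 10 tert-butyldiphenylsilyl ether of (2R)-2-(6-hydroxy-6-methyl-1,2-dioxan-3-yl)propan-1-ol (C3 epimers and C6 anomers), via hydroperoxy ketone 9 (not isolated)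
Conditions: Co(acac)2 (cat.), O2 (1 atm), 1,2-dichloroethane, 40 °C
Reagents that add atoms: dioxygen, O=O
Why: Co(acac)2 and O2 turn the tertiary cyclobutanol into its alkoxy radical, which undergoes strain-driven β-scission of the C6–C3 bond to the secondary C3 radical; this captures O2, the peroxyl radical is reduced to hydroperoxide 9 by the cobalt redox couple, and 9 closes onto the methyl ketone. The closest known reaction type is the cobalt-catalysed aerobic ring expansion of 2-substituted cyclobutanols to 1,2-dioxan-3-ols. The 1,2-dioxane closes by 6-exo-trig addition of the hydroperoxide oxygen to the C6 carbonyl, so that overall O2 is inserted into one C–C bond of the four-membered ring (expansion by two atoms). Of the new stereocentres, C6 is a hemiketal carbon under thermodynamic control that is erased in step 8, whereas C3 comes from a planar open-chain radical on which the neighbouring stereocentre exerts no dependable facial bias, so both C3 epimers are expected and are parted at step 8. The step needs β-scission toward C3 and not toward C5 or the methyl group, which the substrate secures because only cleavage of the C6–C3 ring bond both releases the ring strain and gives a secondary radical.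

Step 7
Reactants: 10 tert-butyldiphenylsilyl ether of (2R)-2-(6-hydroxy-6-methyl-1,2-dioxan-3-yl)propan-1-ol
Product: 11 tert-butyldiphenylsilyl ether of (2R)-2-(6-methoxy-6-methyl-1,2-dioxan-3-yl)propan-1-ol (C3 epimers and C6 anomers)
Conditions: MeOH, PPTS (cat.), 4 Å molecular sieves, rt
Reagents that add atoms: methanol, CO
Why: Acid-catalysed exchange of the hemiketal hydroxyl for methoxy (ketalisation) locks the cyclic peroxide against ring-chain tautomerism and supplies the leaving group for step 8.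

Step 8
Reactants: 11 tert-butyldiphenylsilyl ether of (2R)-2-(6-methoxy-6-methyl-1,2-dioxan-3-yl)propan-1-ol
Product: 13 tert-butyldiphenylsilyl ether of (2R)-2-[(3S,6R)-6-methyl-6-(prop-2-en-1-yl)-1,2-dioxan-3-yl]propan-1-ol, via peroxycarbenium triflate 12 (not isolated)
Conditions: allylSiMe3, TMSOTf (cat.), CH2Cl2, −78 °C; chromatographic separation of diastereomers
Reagents that add atoms: allyltrimethylsilane, C=CC[Si](C)(C)C
Why: TMSOTf ionises the ketal to the six-membered peroxycarbenium ion, whose half-chair with the C3 side chain pseudo-equatorial is attacked by the allylsilane along the axial trajectory (Hosomi–Sakurai-type allylation of a cyclic peroxyketal, stereoelectronic control as in six-membered oxocarbenium ions), so the allyl group should enter cis to the C3 substituent with the methyl group equatorial; the diastereomer that comes from the C3-epimeric part of 11 is removed here.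

Step 9
Reactants: 13 tert-butyldiphenylsilyl ether of (2R)-2-[(3S,6R)-6-methyl-6-(prop-2-en-1-yl)-1,2-dioxan-3-yl]propan-1-ol
Product: 15 tert-butyldiphenylsilyl ether of (2R)-2-[(3S,6S)-6-(3-hydroxypropyl)-6-methyl-1,2-dioxan-3-yl]propan-1-ol, via B-alkyl-9-BBN borane 14 (not isolated)
Conditions: 9-BBN, THF, 0 °C to rt; then NaOH, H2O2, 0 °C
Reagents that add atoms: hydrogen peroxide, OO
Why: Anti-Markovnikov hydroboration of the terminal alkene and oxidation of the C–B bond (hydroboration–oxidation) place oxygen on C3'; the hindered dialkyl peroxide should be inert to 9-BBN and to cold alkaline H2O2.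

Step 10
Reactants: 15 tert-butyldiphenylsilyl ether of (2R)-2-[(3S,6S)-6-(3-hydroxypropyl)-6-methyl-1,2-dioxan-3-yl]propan-1-ol
Product: 16 tert-butyldiphenylsilyl ether of (2R)-2-[(3S,6R)-6-methyl-6-(3-oxopropyl)-1,2-dioxan-3-yl]propan-1-ol
Conditions: Dess–Martin periodinane, CH2Cl2, rt
Reagents that add atoms: none
Why: Dess–Martin oxidation under neutral conditions gives the aldehyde without touching the O–O bond or the silyl ether.

Step 11
Reactants: 17 6-methoxy-3,4-dihydronaphthalen-1(2H)-one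
Product: 18 6-methoxy-1,1-dimethyl-1,2,3,4-tetrahydronaphthalene
Conditions: Me2Zn, TiCl4, CH2Cl2, −30 °C to rt
Reagents that add atoms: dimethylzinc, C[Zn]C
Why: Geminal dimethylation of the aryl ketone: Me2TiCl2 formed in the flask adds one methyl, and the benzylic titanium alkoxide, stabilised by the para methoxy group, ionises and takes up the second.

Step 12
Reactants: 18 6-methoxy-1,1-dimethyl-1,2,3,4-tetrahydronaphthalene
Product: 19 5,5-dimethyl-5,6,7,8-tetrahydronaphthalen-2-ol
Conditions: BBr3, CH2Cl2, −78 °C to 0 °C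
Reagents that add atoms: none
Why: Lewis-acid cleavage of the aryl methyl ether frees the phenol so that a silyl group can take the place of methyl.

Step 13
Reactants: 19 5,5-dimethyl-5,6,7,8-tetrahydronaphthalen-2-ol
Product: 20 tert-butyl[(5,5-dimethyl-5,6,7,8-tetrahydronaphthalen-2-yl)oxy]dimethylsilane
Conditions: TBSCl, imidazole, DMF, rt
Reagents that add atoms: tert-butyl(chloro)dimethylsilane, CC(C)(C)[Si](C)(C)Cl
Why: Silylation of the phenol gives the aryl silyl ether that the Birch reduction turns directly into a regiodefined silyl enol ether.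

Step 14
Reactants: 20 tert-butyl[(5,5-dimethyl-5,6,7,8-tetrahydronaphthalen-2-yl)oxy]dimethylsilane
Product: 21 tert-butyl[(5,5-dimethyl-1,4,5,6,7,8-hexahydronaphthalen-2-yl)oxy]dimethylsilane
Conditions: Li, NH3 (l), THF, t-BuOH, −78 °C; NH4Cl
Reagents that add atoms: none
Why: Birch reduction of the aryl silyl ether protonates C1 and C4, leaving the silyl enol ether C2=C3 and the tetrasubstituted C4a=C8a bond, that is the skipped diene of ring B with fixed enol regiochemistry.

Step 15
Reactants: 21 tert-butyl[(5,5-dimethyl-1,4,5,6,7,8-hexahydronaphthalen-2-yl)oxy]dimethylsilane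
Product: 23 5,5-dimethyl-1,4,5,6,7,8-hexahydronaphthalen-2-yl trifluoromethanesulfonate, via cesium enolate 22 (not isolated)
Conditions: CsF, PhNTf2, DME, rt
Reagents that add atoms: N-phenylbis(trifluoromethanesulfonimide), O=S(=O)(N(c1ccccc1)S(=O)(=O)C(F)(F)F)C(F)(F)F
Why: Fluoride cleaves the silyl enol ether to the enolate, which is O-sulfonylated before any proton transfer to the doubly allylic C1 position, so the C2=C3 regiochemistry is kept (regiospecific enol triflate formation).

Step 16
Reactants: 23 5,5-dimethyl-1,4,5,6,7,8-hexahydronaphthalen-2-yl trifluoromethanesulfonate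
Product: 24 (5,5-dimethyl-1,4,5,6,7,8-hexahydronaphthalen-2-yl)trimethylstannane
Conditions: Me3SnSnMe3, Pd(PPh3)4 (cat.), LiCl, THF, 65 °C
Reagents that add atoms: hexamethylditin, C[Sn](C)(C)[Sn](C)(C)C
Why: Palladium-catalysed stannylation of the enol triflate (Stille-type triflate-to-tin exchange) gives a storable precursor of the vinyllithium without moving either double bond.

Step 17
Reactants: 24 (5,5-dimethyl-1,4,5,6,7,8-hexahydronaphthalen-2-yl)trimethylstannane; 16 tert-butyldiphenylsilyl ether of (2R)-2-[(3S,6R)-6-methyl-6-(3-oxopropyl)-1,2-dioxan-3-yl]propan-1-ol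
Product: 26 tert-butyldiphenylsilyl ether of (2R)-2-[(3S,6S)-6-[3-(5,5-dimethyl-1,4,5,6,7,8-hexahydronaphthalen-2-yl)-3-hydroxypropyl]-6-methyl-1,2-dioxan-3-yl]propan-1-ol (both C3' epimers), via dienyllithium 25 (not isolated)
Conditions: 24, MeLi, THF, −78 °C; then 16, −78 °C; NH4Cl (aq)
Reagents that add atoms: none
Why: Tin–lithium exchange gives the vinyllithium with the C2=C3 bond in place, and its 1,2-addition to the unhindered aldehyde at −78 °C should outrun attack on the hindered O–O bond; the carbinol centre is not controlled and is erased in step 18.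

Step 18
Reactants: 26 tert-butyldiphenylsilyl ether of (2R)-2-[(3S,6S)-6-[3-(5,5-dimethyl-1,4,5,6,7,8-hexahydronaphthalen-2-yl)-3-hydroxypropyl]-6-methyl-1,2-dioxan-3-yl]propan-1-ol
Product: 29 tert-butyldiphenylsilyl ether of (2R)-2-[(3S,6S)-6-[(3Z)-3-(5,5-dimethyl-3,4,5,6,7,8-hexahydronaphthalen-2(1H)-ylidene)propyl]-6-methyl-1,2-dioxan-3-yl]propan-1-ol, via sulfonylhydrazine 27 (not isolated), via allylic diazene 28 (not isolated)
Conditions: 2-nitrobenzenesulfonylhydrazide (NBSH), PPh3, DEAD, N-methylmorpholine, −30 °C to rt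
Reagents that add atoms: none
Why: Mitsunobu displacement by NBSH, loss of sulfinic acid and retro-ene loss of N2 from the allylic diazene deliver hydrogen to C3 and move the double bond to the exocyclic C2=C3' position (allylic diazene reductive transposition); the chain should sit pseudo-equatorial in the six-membered transition state and so end cis to C1 (Z), as in related sigmatropic routes to trisubstituted alkenes, while the C4a=C8a bond is untouched.

Step 19
Reactants: 29 tert-butyldiphenylsilyl ether of (2R)-2-[(3S,6S)-6-[(3Z)-3-(5,5-dimethyl-3,4,5,6,7,8-hexahydronaphthalen-2(1H)-ylidene)propyl]-6-methyl-1,2-dioxan-3-yl]propan-1-ol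
Product: 30 (2R)-2-[(3S,6S)-6-[(3Z)-3-(5,5-dimethyl-3,4,5,6,7,8-hexahydronaphthalen-2(1H)-ylidene)propyl]-6-methyl-1,2-dioxan-3-yl]propan-1-ol
Conditions: TBAF, AcOH, THF, 0 °C to rt
Reagents that add atoms: none
Why: Fluoride desilylation buffered with acetic acid frees the primary alcohol; the dialkyl peroxide and the skipped diene are inert to these conditions.

Step 20
Reactants: 30 (2R)-2-[(3S,6S)-6-[(3Z)-3-(5,5-dimethyl-3,4,5,6,7,8-hexahydronaphthalen-2(1H)-ylidene)propyl]-6-methyl-1,2-dioxan-3-yl]propan-1-ol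
Product: 32 (2S)-2-[(3S,6S)-6-[(3Z)-3-(5,5-dimethyl-3,4,5,6,7,8-hexahydronaphthalen-2(1H)-ylidene)propyl]-6-methyl-1,2-dioxan-3-yl]propanoic acid, via aldehyde 31 (not isolated)
Conditions: TEMPO (cat.), PhI(OAc)2, MeCN–H2O (pH 7 buffer), rt
Reagents that add atoms: water, O
Why: Oxoammonium oxidation of the primary alcohol through the aldehyde hydrate to the acid at neutral pH avoids base-induced β-elimination of the peroxide and epimerisation at C2 and should spare the alkenes.

**Compound list**

1 | methyl (2R)-3-hydroxy-2-methylpropanoate | C[C@H](CO)C(=O)OC | starting material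
2 | methyl (2R)-3-[(tert-butyldiphenylsilyl)oxy]-2-methylpropanoate | C[C@H](CO[Si](c1ccccc1)(c2ccccc2)C(C)(C)C)C(=O)OC | intermediate
3 | (2R)-3-[(tert-butyldiphenylsilyl)oxy]-2-methylpropanal | C[C@H](CO[Si](c1ccccc1)(c2ccccc2)C(C)(C)C)C=O | intermediate
4 | cyclopropyl phenyl sulfide | C1CC1Sc2ccccc2 | starting material
5 | 1-lithio-1-(phenylsulfanyl)cyclopropane | [Li]C1(CC1)Sc2ccccc2 | intermediate (not isolated)
6 | (2R)-3-[(tert-butyldiphenylsilyl)oxy]-2-methyl-1-[1-(phenylsulfanyl)cyclopropyl]propan-1-ol (C1 epimers) | C[C@H](CO[Si](c1ccccc1)(c2ccccc2)C(C)(C)C)C(O)C3(CC3)Sc4ccccc4 | intermediate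
7 | 2-[(2S)-1-[(tert-butyldiphenylsilyl)oxy]propan-2-yl]cyclobutan-1-one (ring epimers) | C[C@H](CO[Si](c1ccccc1)(c2ccccc2)C(C)(C)C)C3CCC3=O | intermediate
8 | 2-[(2S)-1-[(tert-butyldiphenylsilyl)oxy]propan-2-yl]-1-methylcyclobutan-1-ol (ring stereoisomers) | C[C@H](CO[Si](c1ccccc1)(c2ccccc2)C(C)(C)C)C3CCC3(C)O | intermediate
9 | (6R)-7-[(tert-butyldiphenylsilyl)oxy]-5-hydroperoxy-6-methylheptan-2-one (C5 epimers) | C[C@H](CO[Si](c1ccccc1)(c2ccccc2)C(C)(C)C)C(OO)CCC(C)=O | intermediate (not isolated)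
10 | tert-butyldiphenylsilyl ether of (2R)-2-(6-hydroxy-6-methyl-1,2-dioxan-3-yl)propan-1-ol (C3 epimers, C6 anomers) | C[C@H](CO[Si](c1ccccc1)(c2ccccc2)C(C)(C)C)C3CCC(C)(O)OO3 | intermediate
11 | tert-butyldiphenylsilyl ether of (2R)-2-(6-methoxy-6-methyl-1,2-dioxan-3-yl)propan-1-ol (C3 epimers, C6 anomers) | C[C@H](CO[Si](c1ccccc1)(c2ccccc2)C(C)(C)C)C3CCC(C)(OC)OO3 | intermediate
12 | 6-methyl-1,2-dioxan-1-ium-6-ylidene (peroxycarbenium) triflate bearing the (2R)-1-silyloxypropan-2-yl group at C3 (C3 epimers) | C[C@H](CO[Si](c1ccccc1)(c2ccccc2)C(C)(C)C)C3CCC(C)=[O+]O3.[O-]S(=O)(=O)C(F)(F)F | intermediate (not isolated)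
13 | tert-butyldiphenylsilyl ether of (2R)-2-[(3S,6R)-6-methyl-6-(prop-2-en-1-yl)-1,2-dioxan-3-yl]propan-1-ol | C[C@H](CO[Si](c1ccccc1)(c2ccccc2)C(C)(C)C)[C@@H]3CC[C@](C)(CC=C)OO3 | intermediate
14 | B-alkyl-9-borabicyclo[3.3.1]nonane from 13 (boron on C3') | C[C@H](CO[Si](c1ccccc1)(c2ccccc2)C(C)(C)C)[C@@H]3CC[C@](C)(CCCB4C5CCCC4CCC5)OO3 | intermediate (not isolated)
15 | tert-butyldiphenylsilyl ether of (2R)-2-[(3S,6S)-6-(3-hydroxypropyl)-6-methyl-1,2-dioxan-3-yl]propan-1-ol | C[C@H](CO[Si](c1ccccc1)(c2ccccc2)C(C)(C)C)[C@@H]3CC[C@](C)(CCCO)OO3 | intermediate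
16 | tert-butyldiphenylsilyl ether of (2R)-2-[(3S,6R)-6-methyl-6-(3-oxopropyl)-1,2-dioxan-3-yl]propan-1-ol | C[C@H](CO[Si](c1ccccc1)(c2ccccc2)C(C)(C)C)[C@@H]3CC[C@](C)(CCC=O)OO3 | intermediate
17 | 6-methoxy-3,4-dihydronaphthalen-1(2H)-one | COc1ccc2c(c1)CCCC2=O | starting material
18 | 6-methoxy-1,1-dimethyl-1,2,3,4-tetrahydronaphthalene | COc1ccc2c(c1)CCCC2(C)C | intermediate
19 | 5,5-dimethyl-5,6,7,8-tetrahydronaphthalen-2-ol | Oc1ccc2c(c1)CCCC2(C)C | intermediate
20 | tert-butyl[(5,5-dimethyl-5,6,7,8-tetrahydronaphthalen-2-yl)oxy]dimethylsilane | CC(C)(C)[Si](C)(C)Oc1ccc2c(c1)CCCC2(C)C | intermediate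
21 | tert-butyl[(5,5-dimethyl-1,4,5,6,7,8-hexahydronaphthalen-2-yl)oxy]dimethylsilane | CC(C)(C)[Si](C)(C)OC1=CCC2=C(C1)CCCC2(C)C | intermediate
22 | cesium 5,5-dimethyl-1,4,5,6,7,8-hexahydronaphthalen-2-olate | [Cs+].[O-]C1=CCC2=C(C1)CCCC2(C)C | intermediate (not isolated)
23 | 5,5-dimethyl-1,4,5,6,7,8-hexahydronaphthalen-2-yl trifluoromethanesulfonate | O=S(=O)(OC1=CCC2=C(C1)CCCC2(C)C)C(F)(F)F | intermediate
24 | (5,5-dimethyl-1,4,5,6,7,8-hexahydronaphthalen-2-yl)trimethylstannane | C[Sn](C)(C)C1=CCC2=C(C1)CCCC2(C)C | intermediate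
25 | (5,5-dimethyl-1,4,5,6,7,8-hexahydronaphthalen-2-yl)lithium | [Li]C1=CCC2=C(C1)CCCC2(C)C | intermediate (not isolated)
26 | tert-butyldiphenylsilyl ether of (2R)-2-[(3S,6S)-6-[3-(5,5-dimethyl-1,4,5,6,7,8-hexahydronaphthalen-2-yl)-3-hydroxypropyl]-6-methyl-1,2-dioxan-3-yl]propan-1-ol (C3' epimers) | C[C@H](CO[Si](c1ccccc1)(c2ccccc2)C(C)(C)C)[C@@H]3CC[C@](C)(CCC(O)C4=CCC5=C(C4)CCCC5(C)C)OO3 | intermediate
27 | N-(2-nitrobenzenesulfonyl)-N-alkylhydrazine from 26 (nitrogen on C3') | C[C@H](CO[Si](c1ccccc1)(c2ccccc2)C(C)(C)C)[C@@H]3CC[C@](C)(CCC(N(N)S(=O)(=O)c6ccccc6[N+](=O)[O-])C4=CCC5=C(C4)CCCC5(C)C)OO3 | intermediate (not isolated)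
28 | allylic monoalkyl diazene from 27 | C[C@H](CO[Si](c1ccccc1)(c2ccccc2)C(C)(C)C)[C@@H]3CC[C@](C)(CCC(N=N)C4=CCC5=C(C4)CCCC5(C)C)OO3 | intermediate (not isolated)
29 | tert-butyldiphenylsilyl ether of (2R)-2-[(3S,6S)-6-[(3Z)-3-(5,5-dimethyl-3,4,5,6,7,8-hexahydronaphthalen-2(1H)-ylidene)propyl]-6-methyl-1,2-dioxan-3-yl]propan-1-ol | C[C@H](CO[Si](c1ccccc1)(c2ccccc2)C(C)(C)C)[C@@H]3CC[C@](C)(CC/C=C4/CCC5=C(CCCC5(C)C)C4)OO3 | intermediate
30 | (2R)-2-[(3S,6S)-6-[(3Z)-3-(5,5-dimethyl-3,4,5,6,7,8-hexahydronaphthalen-2(1H)-ylidene)propyl]-6-methyl-1,2-dioxan-3-yl]propan-1-ol | C[C@H](CO)[C@@H]1CC[C@](C)(CC/C=C2/CCC3=C(CCCC3(C)C)C2)OO1 | intermediate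
31 | (2S)-2-[(3S,6S)-6-[(3Z)-3-(5,5-dimethyl-3,4,5,6,7,8-hexahydronaphthalen-2(1H)-ylidene)propyl]-6-methyl-1,2-dioxan-3-yl]propanal | C[C@H](C=O)[C@@H]1CC[C@](C)(CC/C=C2/CCC3=C(CCCC3(C)C)C2)OO1 | intermediate (not isolated)
32 | (2S)-2-[(3S,6S)-6-[(3Z)-3-(5,5-dimethyl-3,4,5,6,7,8-hexahydronaphthalen-2(1H)-ylidene)propyl]-6-methyl-1,2-dioxan-3-yl]propanoic acid | C[C@H](C(=O)O)[C@@H]1CC[C@](C)(CC/C=C2/CCC3=C(CCCC3(C)C)C2)OO1 | target

**Step count and risks**

Total step count: 20. Longest linear sequence: 14 steps (steps 1–10 and 17–20); the bicyclic fragment takes steps 11–16.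

Steps most likely to fail:

Step 6. Oxygen capture by the open-chain C3 radical is not steered by the neighbouring stereocentre, and part of the alkoxy radical may fragment toward C5, so a large part of the material enters the wrong C3 series and is lost at step 8. The fallback builds the C3–O bond by polar displacement instead of radical capture. It sets out from 3: Felkin–Anh-controlled addition of the Grignard reagent of 2-(2-bromoethyl)-2-methyl-1,3-dioxolane (THF, −78 °C) should give mainly the syn alcohol (2R,3R)-1-[(tert-butyldiphenylsilyl)oxy]-2-methyl-5-(2-methyl-1,3-dioxolan-2-yl)pentan-3-ol F1. Mesylation (MsCl, Et3N) should give its methanesulfonate F2. Displacement with H2O2 and KOH with inversion should give tert-butyl{[(2R,3S)-3-hydroperoxy-2-methyl-5-(2-methyl-1,3-dioxolan-2-yl)pentyl]oxy}diphenylsilane F3. MeOH with p-TsOH should remove the dioxolane and close the hydroperoxide onto the ketone to the C3-homogeneous tert-butyldiphenylsilyl ether of (2R)-2-[(3S)-6-methoxy-6-methyl-1,2-dioxan-3-yl]propan-1-ol F4. Under the conditions of step 8, F4 should give 13, where the route is rejoined.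

Step 18. The retro-ene step may prefer, or fail to discriminate against, the transition state that places the chain cis to C3, and the phosphine may attack the O–O bond during the Mitsunobu stage. The fallback uses the regioisomeric ring diene, in which hydrogen is delivered to C1, so the opposite transition-state preference leads to the Z alkene. It sets out from 21: TBAF with AcOH should give 5,5-dimethyl-3,4,5,6,7,8-hexahydronaphthalen-2(1H)-one F5. LDA then PhNTf2 (THF, −78 °C) should enolise toward the doubly activated C1 and give 5,5-dimethyl-3,4,5,6,7,8-hexahydronaphthalen-2-yl trifluoromethanesulfonate F6. Me3SnSnMe3, Pd(PPh3)4 and LiCl should give (5,5-dimethyl-3,4,5,6,7,8-hexahydronaphthalen-2-yl)trimethylstannane F7. MeLi then 16, as in step 17, should give the tert-butyldiphenylsilyl ether of (2R)-2-[(3S,6S)-6-[3-(5,5-dimethyl-3,4,5,6,7,8-hexahydronaphthalen-2-yl)-3-hydroxypropyl]-6-methyl-1,2-dioxan-3-yl]propan-1-ol F8. NBSH, PPh3 and DEAD on F8 should give 29, where the route is rejoined. If neither regioisomer shows a useful preference, the alkene isomers would have to be separated.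

Step 17. The vinyllithium may attack the O–O bond or abstract a doubly allylic hydrogen from C1 of another diene molecule instead of adding to the aldehyde. The fallback joins the fragments by palladium-catalysed acylation without an organolithium. It sets out from 16: Pinnick oxidation (NaClO2, NaH2PO4, 2-methyl-2-butene) should give the tert-butyldiphenylsilyl ether of (2R)-2-[(3S,6R)-6-(2-carboxyethyl)-6-methyl-1,2-dioxan-3-yl]propan-1-ol F9. Oxalyl chloride with catalytic DMF should give the corresponding acid chloride F10. Stille acylation of 24 with F10 (PhCH2Pd(PPh3)2Cl cat., CHCl3, 60 °C) should give the tert-butyldiphenylsilyl ether of (2R)-2-[(3S,6R)-6-[3-(5,5-dimethyl-1,4,5,6,7,8-hexahydronaphthalen-2-yl)-3-oxopropyl]-6-methyl-1,2-dioxan-3-yl]propan-1-ol F11. Luche reduction (NaBH4, CeCl3·7H2O, MeOH, −78 °C) should give 26, where the route is rejoined.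

Further compounds
F1 | step 6 | (2R,3R)-1-[(tert-butyldiphenylsilyl)oxy]-2-methyl-5-(2-methyl-1,3-dioxolan-2-yl)pentan-3-ol | C[C@H](CO[Si](c1ccccc1)(c2ccccc2)C(C)(C)C)[C@H](O)CCC3(C)OCCO3
F2 | step 6 | (2R,3R)-1-[(tert-butyldiphenylsilyl)oxy]-2-methyl-5-(2-methyl-1,3-dioxolan-2-yl)pentan-3-yl methanesulfonate | C[C@H](CO[Si](c1ccccc1)(c2ccccc2)C(C)(C)C)[C@H](OS(C)(=O)=O)CCC3(C)OCCO3
F3 | step 6 | tert-butyl{[(2R,3S)-3-hydroperoxy-2-methyl-5-(2-methyl-1,3-dioxolan-2-yl)pentyl]oxy}diphenylsilane | C[C@H](CO[Si](c1ccccc1)(c2ccccc2)C(C)(C)C)[C@@H](OO)CCC3(C)OCCO3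
F4 | step 6 | tert-butyldiphenylsilyl ether of (2R)-2-[(3S)-6-methoxy-6-methyl-1,2-dioxan-3-yl]propan-1-ol (C6 anomers) | C[C@H](CO[Si](c1ccccc1)(c2ccccc2)C(C)(C)C)[C@@H]3CCC(C)(OC)OO3
F5 | step 18 | 5,5-dimethyl-3,4,5,6,7,8-hexahydronaphthalen-2(1H)-one | O=C1CCC2=C(C1)CCCC2(C)C
F6 | step 18 | 5,5-dimethyl-3,4,5,6,7,8-hexahydronaphthalen-2-yl trifluoromethanesulfonate | O=S(=O)(OC1=CC2=C(CC1)C(C)(C)CCC2)C(F)(F)F
F7 | step 18 | (5,5-dimethyl-3,4,5,6,7,8-hexahydronaphthalen-2-yl)trimethylstannane | C[Sn](C)(C)C1=CC2=C(CC1)C(C)(C)CCC2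
F8 | step 18 | tert-butyldiphenylsilyl ether of (2R)-2-[(3S,6S)-6-[3-(5,5-dimethyl-3,4,5,6,7,8-hexahydronaphthalen-2-yl)-3-hydroxypropyl]-6-methyl-1,2-dioxan-3-yl]propan-1-ol (C3' epimers) | C[C@H](CO[Si](c1ccccc1)(c2ccccc2)C(C)(C)C)[C@@H]3CC[C@](C)(CCC(O)C4=CC5=C(CC4)C(C)(C)CCC5)OO3
F9 | step 17 | tert-butyldiphenylsilyl ether of (2R)-2-[(3S,6R)-6-(2-carboxyethyl)-6-methyl-1,2-dioxan-3-yl]propan-1-ol | C[C@H](CO[Si](c1ccccc1)(c2ccccc2)C(C)(C)C)[C@@H]3CC[C@](C)(CCC(=O)O)OO3
F10 | step 17 | tert-butyldiphenylsilyl ether of (2R)-2-[(3S,6R)-6-(3-chloro-3-oxopropyl)-6-methyl-1,2-dioxan-3-yl]propan-1-ol | C[C@H](CO[Si](c1ccccc1)(c2ccccc2)C(C)(C)C)[C@@H]3CC[C@](C)(CCC(=O)Cl)OO3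
F11 | step 17 | tert-butyldiphenylsilyl ether of (2R)-2-[(3S,6R)-6-[3-(5,5-dimethyl-1,4,5,6,7,8-hexahydronaphthalen-2-yl)-3-oxopropyl]-6-methyl-1,2-dioxan-3-yl]propan-1-ol | C[C@H](CO[Si](c1ccccc1)(c2ccccc2)C(C)(C)C)[C@@H]3CC[C@](C)(CCC(=O)C4=CCC5=C(C4)CCCC5(C)C)OO3
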